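Everything rests on opening ring A at C3–C4 and C5–C10. In the target the ester carbon C19 on quaternary C4 and the ring-B carbon C6 on C5 sit on the same face of ring A, which is the imprint of a butenolide whose double bond was C4=C5. A single Diels–Alder reaction of 2-(trimethylsilyloxy)buta-1,3-diene with the 3-methylbutenolide 4 therefore closes ring A, fixes C4 and C5 in the absolute sense and leaves a masked ketone at C1. Precursor 4 is a lactone acetal: its acetal carbon is C6 and its menthyloxy group blocks one face. Ring B (aldol at C10) and C9 (Claisen shift from C1) follow.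

Key step: step 3

Remark: halimane numbering is used (ring A = C1–C5 and C10; ring B = C5–C10; C19 = ester carbon on C4; C17 and C20 = methyl groups on C8 and C9; C11–C15 = side chain). C1 in 7–10 and 12, C8 in 12–15, C9 in 14 and C10 in 14 and 17 are transient mixtures that later steps erase or fix, so their SMILES carry no descriptor there.

Step 1
Reactants: 1 citraconic anhydride
Product: 2 5-hydroxy-3-methylfuran-2(5H)-one
Conditions: LiAlH(OtBu)3 (1.05 equiv), THF, −78 → −20 °C; 1 M HCl
Reagents that add atoms: none
Why: Partial reduction of a cyclic anhydride with a bulky alkoxyaluminium hydride, which should attack the less hindered carbonyl group (the one flanked by the vinylic CH and not by the methyl-bearing carbon) and stop at the lactol because the tetrahedral aluminate survives until work-up.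

Step 2
Reactants: 2 5-hydroxy-3-methylfuran-2(5H)-one; 3 (−)-menthol
Product: 4 (5R)-5-(l-menthyloxy)-3-methylfuran-2(5H)-one
Conditions: CSA (0.05 equiv), toluene, reflux, Dean–Stark; crystallisation from hexane at −20 °C, mother liquor re-equilibrated with CSA
Reagents that add atoms: none
Why: Acid-catalysed acetalisation of the lactol gives both acetal epimers, which interconvert through the oxocarbenium ion, so selective crystallisation of the (5R) epimer with re-equilibration of the mother liquor should funnel the material into 4, the menthyl stereocentres coming unchanged from 3.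

Step 3
Reactants: 4 (5R)-5-(l-menthyloxy)-3-methylfuran-2(5H)-one; 5 2-(trimethylsilyloxy)buta-1,3-diene
Product: 6 cis-fused ring-A lactone acetal carrying the C1 trimethylsilyl enol ether
Conditions: 5 (4 equiv), BHT (0.05 equiv), toluene, 120 °C, sealed tube
Reagents that add atoms: none
Why: A concerted but asynchronous thermal [4+2] cycloaddition (normal-demand Diels–Alder reaction) joins the electron-rich diene 5 to the C4=C5 bond of the electron-poor butenolide 4, the closest known reaction type being the thermal addition of 5-menthyloxy-2(5H)-furanones to 2-silyloxydienes. Ring A closes in one suprafacial–suprafacial event as a six-membered carbocycle, bonds C3–C4 and C5–C10 being made together, so the lactone carbonyl carbon on C4 and C6 on C5 are forced cis. Both new stereocentres, C4 and C5, are controlled by the acetal carbon C6, because the diene adds to the butenolide face anti to the menthyloxy group, which gives the C4 and C5 configurations of the target. The step needs regioselectivity and facial selectivity; the first is secured by donor–acceptor polarisation (the diene CH2 next to the silyloxy carbon is the nucleophilic end and bonds to the electrophilic β-carbon C5, which leaves the enol ether at C1=C2), the second by the alkoxy group on the rigid five-membered ring. The diene termini are unsubstituted, so no endo/exo question arises, and the α-methyl group only slows the reaction, which is why excess diene and 120 °C are used.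

Step 4
Reactants: 6 cis-fused ring-A lactone acetal carrying the C1 trimethylsilyl enol ether
Product: 8 bicyclic hydroxy lactone (both C1 epimers), via potassium dihydroxy carboxylate 7 (not isolated)
Conditions: NaBH4 (4 equiv), KOH (3 equiv), EtOH/H2O, 0 → 50 °C; then 2 M HCl to pH 2, 20 °C
Reagents that add atoms: none
Why: Saponification of the lactone acetal with borohydride reduction in the same pot, in which hydroxide opens the pseudo-ester to the C6 aldehyde and expels menthol, NaBH4 reduces the aldehyde as it forms (before the adjacent C5 hydrogen can exchange) and acidification closes the γ-lactone between C19 and C6, while the silyl enol ether is cleaved and the C1 ketone is reduced to an epimer mixture that step 7 returns to the ketone.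

Step 5
Reactants: 8 bicyclic hydroxy lactone (both C1 epimers)
Product: 10 hydroxy selenide methyl ester, via sodium carboxylate 9 (not isolated)
Conditions: (PhSe)2 (0.8 equiv), NaBH4 (1.7 equiv), DMF, 120 °C; then MeI (4 equiv), 20 °C; aq. NH4Cl
Reagents that add atoms: diphenyl diselenide, c1ccccc1[Se][Se]c1ccccc1; iodomethane, IC
Why: SN2 opening of a γ-lactone at its O-alkyl carbon by the soft, weakly basic benzeneselenolate ion turns C6 into a primary alkyl selenide without touching C4 or C5, and O-alkylation of the liberated carboxylate with MeI installs the C19 methyl ester of the target.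

Step 6
Reactants: 10 hydroxy selenide methyl ester; 11 3-methylbut-3-en-2-one
Product: 12 hydroxy keto ester carrying the C6–C9 chain
Conditions: 11 (5 equiv), Bu3SnH (1.3 equiv, slow addition), AIBN (0.1 equiv), toluene, 85 °C
Reagents that add atoms: none
Why: Giese reaction, in which Bu3Sn• abstracts the phenylseleno group, the nucleophilic primary C6 radical adds to the unsubstituted terminus of the enone (which becomes C7) and the α-keto radical at C8 takes hydrogen from Bu3SnH, so that C7–C9 with both methyl groups arrive in one bond-forming step and C8 forms as both epimers.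

Step 7
Reactants: 12 hydroxy keto ester carrying the C6–C9 chain
Product: 13 1,7-diketone (C1 and C9 ketones)
Conditions: Dess–Martin periodinane (1.5 equiv), CH2Cl2, 0 → 20 °C
Reagents that add atoms: none
Why: Dess–Martin oxidation of the secondary alcohol under neutral conditions converges both C1 epimers on the ketone and leaves C5, which is β and not α to either carbonyl group, untouched.

Step 8
Reactants: 13 1,7-diketone (C1 and C9 ketones)
Product: 17 bicyclic β,γ-unsaturated ketone (C8=C9), via ketol 14 (not isolated), via enone C8 epimers 15 (not isolated), via potassium dienolate 16 (not isolated)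
Conditions: KOtBu (4 equiv), t-BuOH/THF, 25 °C; inverse quench into AcOH/H2O, 0 °C
Reagents that add atoms: none
Why: Intramolecular aldol condensation (the ring-closing half of a Robinson annulation) followed by deconjugation, since of all enolates only attack of C10 on the C9 ketone closes a six-membered ring, the ketol loses water by E1cB, the excess base holds the enone as its extended dienolate and kinetic protonation of that dienolate on the α-carbon C10 gives the β,γ-unsaturated ketone, in which C8 is planar so that the epimer mixture from step 6 is erased on purpose.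

Step 9
Reactants: 17 bicyclic β,γ-unsaturated ketone (C8=C9)
Product: 18 (8R)-enone with the C9=C10 double bond
Conditions: HCl (0.05 M), THF/H2O, 0 °C; NaHCO3 at full conversion
Reagents that add atoms: none
Why: Acid-catalysed conjugation of a β,γ-unsaturated ketone, in which enolisation toward C10 gives the heteroannular dienol and this is protonated at C8 perpendicular to the diene plane and, with ring B held in one half-chair by the ring fusion, on the face anti to H5 (the axial protonation known from steroidal 5-en-3-ones), so that the C8 methyl group ends pseudo-equatorial and cis to H5, provided the reaction is stopped before the enone re-enolises.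

Step 10
Reactants: 18 (8R)-enone with the C9=C10 double bond
Product: 19 (1R)-allylic alcohol
Conditions: NaBH4 (1.2 equiv), CeCl3·7H2O (1.2 equiv), MeOH, −40 °C; aq. NH4Cl
Reagents that add atoms: none
Why: Luche reduction, in which the CeCl3-activated carbonyl group is reduced 1,2 and the small hydride should attack C1 axially, from the face that carries H5, which gives the (1R) alcohol with its oxygen on the face opposite to H5.

Step 11
Reactants: 19 (1R)-allylic alcohol
Product: 20 (1R)-allylic acetate
Conditions: Ac2O (3 equiv), DMAP (0.1 equiv), pyridine, CH2Cl2, 20 °C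
Reagents that add atoms: acetic anhydride, CC(=O)OC(C)=O
Why: DMAP-catalysed acylation of the secondary allylic alcohol under basic conditions, which keeps the C1 configuration and avoids ionisation of the allylic system.

Step 12
Reactants: 20 (1R)-allylic acetate
Product: 23 C12 carboxylic acid with quaternary C9 and the C1=C10 double bond, via silyl ketene acetal 21 (not isolated), via trimethylsilyl ester 22 (not isolated)
Conditions: LiN(i-Pr)2 (1.5 equiv), Me3SiCl/Et3N, THF, −78 °C; then 65 °C; 1 M HCl
Reagents that add atoms: none
Why: Ireland–Claisen [3,3] rearrangement of the acetate-derived silyl ketene acetal, in which A(1,3) strain with the C9 methyl group turns the C1–O bond out of the C9=C10 plane on the face anti to H5 and the suprafacial shift delivers the CH2CO2 unit to that face of C9, which sets the quaternary centre (C11 anti to H5, C20 syn to it) while the double bond moves to C1=C10.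

Step 13
Reactants: 23 C12 carboxylic acid with quaternary C9 and the C1=C10 double bond
Product: 25 C12 primary alcohol, via mixed carbonic anhydride 24 (not isolated)
Conditions: ClCO2Et (1.2 equiv), Et3N (1.3 equiv), THF, 0 °C; then NaBH4 (3 equiv), H2O, 0 °C; 1 M HCl
Reagents that add atoms: none
Why: Activation of the acid as a mixed carbonic anhydride followed by NaBH4 reduction is selective for the C12 carboxyl group, since the hindered methyl ester on C4 and the trisubstituted alkene do not react with NaBH4 at 0 °C.

Step 14
Reactants: 25 C12 primary alcohol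
Product: 26 C12 primary iodide
Conditions: I2 (1.3 equiv), PPh3 (1.3 equiv), imidazole (2 equiv), CH2Cl2, 0 → 20 °C
Reagents that add atoms: iodine, [I][I]
Why: Appel-type iodination (alkoxyphosphonium iodide, then SN2) of an unhindered primary alcohol under nearly neutral conditions.

Step 15
Reactants: 27 but-2-yn-1-ol
Product: 30 (2E)-3-iodobut-2-en-1-ol, via aluminium alkoxide 28 (not isolated), via alkenylzirconocene 29 (not isolated)
Conditions: i-Bu2AlH (1.0 equiv), THF, 0 °C; Cp2Zr(H)Cl (1.3 equiv), 20 °C; I2 (1.4 equiv), −78 °C; 1 M HCl
Reagents that add atoms: iodine, [I][I]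
Why: Hydrozirconation of the alkyne as its aluminium alkoxide is a syn addition that should place zirconium on the methyl-bearing carbon remote from the alkoxide, and iodinolysis of the C–Zr bond with retention then gives the (E)-iodoalkene needed for the trisubstituted double bond.

Step 16
Reactants: 26 C12 primary iodide; 30 (2E)-3-iodobut-2-en-1-ol
Product: 32 (13E)-allylic alcohol with the complete carbon skeleton, via alkylzinc iodide 31 (not isolated)
Conditions: Zn (3 equiv, activated with Me3SiCl and BrCH2CH2Br), LiCl (1.5 equiv), THF, 40 °C; then 30 (1.3 equiv), Pd(OAc)2 (0.03 equiv), SPhos (0.06 equiv), THF, 25 °C, slow addition of 31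
Reagents that add atoms: none
Why: Negishi coupling, in which direct zinc insertion into the primary C–I bond tolerates the ester and cross-coupling of the alkylzinc iodide with the alkenyl iodide on zerovalent palladium joins C12 to C13 with retention of the (E) geometry and faster than protonation of the zinc reagent by the free hydroxyl group.

Step 17
Reactants: 32 (13E)-allylic alcohol with the complete carbon skeleton
Product: 33 CNP0188193.1
Conditions: HCO2H (3 equiv), DCC (1.5 equiv), DMAP (0.05 equiv), CH2Cl2, 0 °C
Reagents that add atoms: formic acid, OC=O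
Why: Carbodiimide-mediated (Steglich-type) esterification of the primary allylic alcohol with formic acid under mild conditions gives the formate without disturbing the methyl ester or the two trisubstituted alkenes.

Compound list

1 | citraconic anhydride (3-methylfuran-2,5-dione) | CC1=CC(=O)OC1=O | starting material
2 | 5-hydroxy-3-methylfuran-2(5H)-one (racemic) | CC1=CC(O)OC1=O | intermediate
3 | (−)-menthol, (1R,2S,5R)-5-methyl-2-(propan-2-yl)cyclohexan-1-ol | CC(C)[C@@H]1CC[C@@H](C)C[C@H]1O | starting material
4 | (5R)-3-methyl-5-{[(1R,2S,5R)-5-methyl-2-(propan-2-yl)cyclohexyl]oxy}furan-2(5H)-one | CC1=C[C@H](O[C@@H]2C[C@H](C)CC[C@H]2C(C)C)OC1=O | intermediate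
5 | 2-(trimethylsilyloxy)buta-1,3-diene | C=CC(=C)O[Si](C)(C)C | starting material
6 | (3R,3aR,7aS)-7a-methyl-3-{[(1R,2S,5R)-5-methyl-2-(propan-2-yl)cyclohexyl]oxy}-5-(trimethylsilyloxy)-3a,4,7,7a-tetrahydro-2-benzofuran-1(3H)-one | O=C1O[C@@H](O[C@@H]3C[C@H](C)CC[C@H]3C(C)C)[C@@H]2CC(O[Si](C)(C)C)=CC[C@]12C | intermediate
7 | potassium (1S,2R)-4-hydroxy-2-(hydroxymethyl)-1-methylcyclohexane-1-carboxylate, both C4 epimers (not isolated) | [K+].[O-]C(=O)[C@@]1(C)CCC(O)C[C@H]1CO | intermediate
8 | (3aR,7aS)-5-hydroxy-7a-methylhexahydro-2-benzofuran-1(3H)-one, both C5 epimers | O=C1OC[C@@H]2CC(O)CC[C@]12C | intermediate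
9 | sodium (1S,2R)-4-hydroxy-1-methyl-2-[(phenylselanyl)methyl]cyclohexane-1-carboxylate, both C4 epimers (not isolated) | [Na+].[O-]C(=O)[C@@]1(C)CCC(O)C[C@H]1C[Se]c1ccccc1 | intermediate
10 | methyl (1S,2R)-4-hydroxy-1-methyl-2-[(phenylselanyl)methyl]cyclohexane-1-carboxylate, both C4 epimers | COC(=O)[C@@]1(C)CCC(O)C[C@H]1C[Se]c1ccccc1 | intermediate
11 | 3-methylbut-3-en-2-one | CC(=O)C(C)=C | starting material
12 | methyl (1S,2R)-4-hydroxy-1-methyl-2-(3-methyl-4-oxopentyl)cyclohexane-1-carboxylate, epimers at the carbinol and side-chain methine carbons | COC(=O)[C@@]1(C)CCC(O)C[C@H]1CCC(C)C(C)=O | intermediate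
13 | methyl (1S,2R)-1-methyl-2-(3-methyl-4-oxopentyl)-4-oxocyclohexane-1-carboxylate, both side-chain epimers | COC(=O)[C@@]1(C)CCC(=O)C[C@H]1CCC(C)C(C)=O | intermediate
14 | methyl (1S,8aR)-5-hydroxy-1,5,6-trimethyl-4-oxodecahydronaphthalene-1-carboxylate, diastereomer mixture (not isolated) | COC(=O)[C@@]1(C)CCC(=O)C2[C@H]1CCC(C)C2(C)O | intermediate
15 | methyl (1S,8aR)-1,5,6-trimethyl-4-oxo-1,2,3,4,6,7,8,8a-octahydronaphthalene-1-carboxylate, both C6 epimers (not isolated) | COC(=O)[C@@]1(C)CCC(=O)C2=C(C)C(C)CC[C@@H]12 | intermediate
16 | potassium dienolate of 15, enolate oxygen on C1, double bonds C1=C10 and C8=C9 (not isolated) | COC(=O)[C@@]1(C)CCC([O-])=C2C(C)=C(C)CC[C@@H]12.[K+] | intermediate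
17 | methyl (1S,8aR)-1,5,6-trimethyl-4-oxo-1,2,3,4,4a,7,8,8a-octahydronaphthalene-1-carboxylate, both C4a epimers | COC(=O)[C@@]1(C)CCC(=O)C2C(C)=C(C)CC[C@@H]12 | intermediate
18 | methyl (1S,6R,8aR)-1,5,6-trimethyl-4-oxo-1,2,3,4,6,7,8,8a-octahydronaphthalene-1-carboxylate | COC(=O)[C@@]1(C)CCC(=O)C2=C(C)[C@H](C)CC[C@@H]12 | intermediate
19 | methyl (1S,4R,6R,8aR)-4-hydroxy-1,5,6-trimethyl-1,2,3,4,6,7,8,8a-octahydronaphthalene-1-carboxylate | COC(=O)[C@@]1(C)CC[C@@H](O)C2=C(C)[C@H](C)CC[C@@H]12 | intermediate
20 | methyl (1S,4R,6R,8aR)-4-(acetyloxy)-1,5,6-trimethyl-1,2,3,4,6,7,8,8a-octahydronaphthalene-1-carboxylate | COC(=O)[C@@]1(C)CC[C@@H](OC(C)=O)C2=C(C)[C@H](C)CC[C@@H]12 | intermediate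
21 | 1-(trimethylsilyloxy)ethenyl ether of 19, the silyl ketene acetal of 20 (not isolated) | COC(=O)[C@@]1(C)CC[C@@H](OC(=C)O[Si](C)(C)C)C2=C(C)[C@H](C)CC[C@@H]12 | intermediate
22 | trimethylsilyl ester of 23 (not isolated) | COC(=O)[C@@]1(C)CCC=C2[C@H]1CC[C@@H](C)[C@]2(C)CC(=O)O[Si](C)(C)C | intermediate
23 | [(1S,2R,4aR,5S)-5-(methoxycarbonyl)-1,2,5-trimethyl-1,2,3,4,4a,5,6,7-octahydronaphthalen-1-yl]acetic acid | COC(=O)[C@@]1(C)CCC=C2[C@H]1CC[C@@H](C)[C@]2(C)CC(=O)O | intermediate
24 | ethyl carbonic anhydride of 23 (not isolated) | COC(=O)[C@@]1(C)CCC=C2[C@H]1CC[C@@H](C)[C@]2(C)CC(=O)OC(=O)OCC | intermediate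
25 | methyl (1S,5S,6R,8aR)-5-(2-hydroxyethyl)-1,5,6-trimethyl-1,2,3,5,6,7,8,8a-octahydronaphthalene-1-carboxylate | COC(=O)[C@@]1(C)CCC=C2[C@H]1CC[C@@H](C)[C@]2(C)CCO | intermediate
26 | methyl (1S,5S,6R,8aR)-5-(2-iodoethyl)-1,5,6-trimethyl-1,2,3,5,6,7,8,8a-octahydronaphthalene-1-carboxylate | COC(=O)[C@@]1(C)CCC=C2[C@H]1CC[C@@H](C)[C@]2(C)CCI | intermediate
27 | but-2-yn-1-ol | CC#CCO | starting material
28 | (but-2-yn-1-yloxy)bis(2-methylpropyl)aluminium (not isolated) | CC#CCO[Al](CC(C)C)CC(C)C | intermediate
29 | (E)-alkenylzirconocene chloride from 28, zirconium on C3 of the butenyl chain (not isolated) | C/C(=C\CO[Al](CC(C)C)CC(C)C)[Zr](Cl)(C1C=CC=C1)C1C=CC=C1 | intermediate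
30 | (2E)-3-iodobut-2-en-1-ol | C/C(I)=C\CO | intermediate
31 | alkylzinc iodide from 26, zinc on C12 (not isolated) | COC(=O)[C@@]1(C)CCC=C2[C@H]1CC[C@@H](C)[C@]2(C)CC[Zn]I | intermediate
32 | methyl (1S,5S,6R,8aR)-5-[(3E)-5-hydroxy-3-methylpent-3-en-1-yl]-1,5,6-trimethyl-1,2,3,5,6,7,8,8a-octahydronaphthalene-1-carboxylate | COC(=O)[C@@]1(C)CCC=C2[C@H]1CC[C@@H](C)[C@]2(C)CC/C(C)=C/CO | intermediate
33 | CNP0188193.1, methyl (1S,5S,6R,8aR)-5-[(3E)-5-(formyloxy)-3-methylpent-3-en-1-yl]-1,5,6-trimethyl-1,2,3,5,6,7,8,8a-octahydronaphthalene-1-carboxylate | COC(=O)[C@@]1(C)CCC=C2[C@H]1CC[C@@H](C)[C@]2(C)CC/C(C)=C/COC=O | target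

Total step count: 17. Longest linear sequence: 16 steps (steps 1–14, 16 and 17, from citraconic anhydride 1); step 15 is a one-step branch.

The three steps most likely to fail:

First, step 3. The α-methyl group may slow the cycloaddition so much that hydrolysis and polymerisation of the diene win. The fallback moves the methyl group to a later alkylation and sets out from 3 and 5. Acetalisation of 3 with 5-hydroxyfuran-2(5H)-one under the conditions of step 2 should give (5R)-5-(l-menthyloxy)furan-2(5H)-one F1, the more reactive, unsubstituted dienophile. F1 and 5 (toluene, 110 °C) should give, with the same regiochemical and facial sense, the C4-unsubstituted adduct F2. Deprotonation of F2 at C4 with LiN(i-Pr)2 (THF, −78 °C) and methylation of the lactone enolate with MeI, which has to keep the five/six ring fusion cis and therefore enters on the face of H5, comes back to the route at 6.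

Second, step 9. The protonation at C8 may show poor facial selectivity, or the enone may drift by re-enolisation toward the epimer with the pseudo-axial methyl group, which is expected to be the more stable one. The fallback replaces reliance on a single kinetic protonation by separation and recycling, and sets out from 18. The unwanted (8S)-enone F3 is separated from 18 by chromatography and put back under the conditions of step 8 (KOtBu, then AcOH), which erase C8 again and come back to the route at 17.

Third, step 12. Enolisation and silylation of the hindered acetate may be incomplete, or the silyl ketene acetal may decompose before the congested [3,3] shift takes place. The fallback avoids enolate chemistry and sets out from 19. Heating with MeC(OMe)2NMe2 (xylene, 140 °C, Eschenmoser–Claisen rearrangement) should give, by the same suprafacial transfer from C1 to C9, the dimethylamide F4. Cp2Zr(H)Cl (THF, 20 °C) should reduce the tertiary amide, and not the ester, to the aldehyde F5, and NaBH4 (MeOH, 0 °C) then comes back to the route at 25.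

Further compounds

F1 | step 3 | (5R)-5-{[(1R,2S,5R)-5-methyl-2-(propan-2-yl)cyclohexyl]oxy}furan-2(5H)-one | O=C1C=C[C@H](O[C@@H]2C[C@H](C)CC[C@H]2C(C)C)O1
F2 | step 3 | (3R,3aR,7aS)-3-{[(1R,2S,5R)-5-methyl-2-(propan-2-yl)cyclohexyl]oxy}-5-(trimethylsilyloxy)-3a,4,7,7a-tetrahydro-2-benzofuran-1(3H)-one | O=C1O[C@@H](O[C@@H]3C[C@H](C)CC[C@H]3C(C)C)[C@@H]2CC(O[Si](C)(C)C)=CC[C@H]12
F3 | step 9 | methyl (1S,6S,8aR)-1,5,6-trimethyl-4-oxo-1,2,3,4,6,7,8,8a-octahydronaphthalene-1-carboxylate | COC(=O)[C@@]1(C)CCC(=O)C2=C(C)[C@@H](C)CC[C@@H]12
F4 | step 12 | methyl (1S,5S,6R,8aR)-5-[2-(dimethylamino)-2-oxoethyl]-1,5,6-trimethyl-1,2,3,5,6,7,8,8a-octahydronaphthalene-1-carboxylate | COC(=O)[C@@]1(C)CCC=C2[C@H]1CC[C@@H](C)[C@]2(C)CC(=O)N(C)C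
F5 | step 12 | methyl (1S,5S,6R,8aR)-1,5,6-trimethyl-5-(2-oxoethyl)-1,2,3,5,6,7,8,8a-octahydronaphthalene-1-carboxylate | COC(=O)[C@@]1(C)CCC=C2[C@H]1CC[C@@H](C)[C@]2(C)CC=O
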